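The six-membered carbocycle is read as a dearomatised phenol. C1 (the quaternary oxirane carbon bearing C7H2OBz) and C4 both carry oxygen, so C1–C6 map onto an achiral 4-(benzoyloxymethyl)-p-quinol with a free tertiary hydroxyl, whose enone arms C2=C3 and C6=C5 are enantiotopic. The oxirane oxygen on C1 is cis to the C2 acetate. A chiral phosphoric acid joins the C1 hydroxyl to acetaldehyde and sends the hemiacetal oxygen to C2, closing a cis-fused 1,3-dioxolane and fixing C1 and C2 in one operation. Ozone later turns the acetal carbon into the C2 acetyl group, substrate control sets C3–C6, and a Mitsunobu dehydration closes the C1–C6 oxirane.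

Key step: step 3

Remark on the chemistry: ring atoms keep the target numbering throughout (C1 bears C7H2OBz, then C2 to C6 around the ring). α is the ring face that carries the oxygen on C1; β is the face that carries C7.

Assumption: the sense of induction of the phosphoric acid is not predicted here. (R)-TRIP is written, and its mirror image is to be used if the first run gives the antipodal dioxolane.

Step 1
Reactants: 1 4-hydroxybenzyl alcohol; 2 benzoic acid
Product: 3 4-hydroxybenzyl benzoate
Conditions: PPh3, diisopropyl azodicarboxylate (DIAD), THF, 0 °C → rt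
Reagents that add atoms: none
Why: Mitsunobu esterification: only the benzylic hydroxyl can become an oxyphosphonium leaving group, and benzoate (far more acidic than the phenol) is the nucleophile that displaces it, so the phenol should emerge free.

Step 2
Reactants: 3 4-hydroxybenzyl benzoate
Product: 4 4-(benzoyloxymethyl)-4-hydroxycyclohexa-2,5-dien-1-one
Conditions: PhI(OAc)2, MeCN/H2O (4:1), 0 °C
Reagents that add atoms: water, O
Why: Oxidative dearomatisation of a para-substituted phenol with a trivalent iodine reagent: the aryloxy-iodane loses iodobenzene and water adds at the para carbon to give the p-quinol, with no stereocentre created because the two ring arms are identical.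

Step 3
Reactants: 4 4-(benzoyloxymethyl)-4-hydroxycyclohexa-2,5-dien-1-one; 5 acetaldehyde
Product: 7 cis-fused dioxolane enone (O1 and O2 α; C7 β; acetal methyl exo; C4 ketone; C5=C6 alkene), via hemiacetal 6 (not isolated)
Conditions: (R)-TRIP [(R)-3,3′-bis(2,4,6-triisopropylphenyl)-1,1′-binaphthyl-2,2′-diyl hydrogen phosphate] (10 mol%), MeCHO (5 equiv), 4 Å MS, ClCH2CH2Cl, sealed vessel, rt
Reagents that add atoms: none
Why: The phosphoric acid catalyses reversible addition of the tertiary C1 hydroxyl to acetaldehyde and then, holding the hemiacetal O–H on its P=O oxygen and the dienone carbonyl on its P–OH, delivers the hemiacetal oxygen to an enone β-carbon (oxa-Michael addition); the closest known reaction type is the chiral phosphoric acid-catalysed acetalisation/oxa-Michael desymmetrisation of p-quinols and p-peroxyquinols. The 1,3-dioxolane closes in the 5-exo-trig mode, and because the short O–C–O tether can reach C2 only on the face that carries O1, the ring fusion is necessarily cis. C2 is set by the catalyst, which must pick one of the two enantiotopic arms (C2 and not C6); C1 becomes stereogenic as a consequence of that choice without a bond being made to it; the acetal carbon is set under thermodynamic control through reversible hemiacetal formation, which places its methyl group on the convex exo face. The only selectivity the step must supply is therefore enantiotopic-group selection, since the two arms are constitutionally identical (no regiochemical issue), C1 is quaternary (no aromatisation) and the tether fixes the relative configuration.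

Step 4
Reactants: 7 cis-fused dioxolane enone
Product: 8 3β-acetoxy dioxolane enone (acetate on C3 trans to O2)
Conditions: Mn(OAc)3·2H2O (3 equiv), benzene/AcOH (10:1), reflux, Dean–Stark
Reagents that add atoms: manganese triacetate (used as its dihydrate), CC(=O)[O-].CC(=O)[O-].CC(=O)[O-].[Mn+3]
Why: Mn(OAc)3 α′-acetoxylation of an enone (manganese enolate, then acetoxy transfer): C3 is the only enolisable position because C1 is quaternary, acetate should enter on the convex β face anti to O2, and the trans-diequatorial O2/OAc arrangement is also the thermodynamically preferred epimer of this epimerisable centre.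

Step 5
Reactants: 8 3β-acetoxy dioxolane enone
Product: 9 3β-acetoxy-4α-hydroxy-5-ene (1α,2α-O-ethylidene acetal, C7 benzoate)
Conditions: NaBH4, CeCl3·7H2O, MeOH, −78 °C
Reagents that add atoms: none
Why: Luche reduction (1,2-selective and only weakly basic at −78 °C): axial hydride attack on the half-chair that keeps O2 and the C3 acetate equatorial should give the pseudoequatorial 4α-alcohol, trans to the C3 acetate and cis-1,3 to O2.

Step 6
Reactants: 9 3β-acetoxy-4α-hydroxy-5-ene
Product: 10 4α-triisopropylsilyl ether of 9
Conditions: iPr3SiOTf, 2,6-lutidine, CH2Cl2, −40 → 0 °C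
Reagents that add atoms: triisopropylsilyl trifluoromethanesulfonate, CC(C)[Si](C(C)C)(C(C)C)OS(=O)(=O)C(F)(F)F
Why: Silylation of a secondary alcohol with a silyl triflate and a hindered pyridine base is fast at low temperature and too weakly basic to move the C3 acetate; the TIPS ether is chosen because it survives OsO4, ozone, amine base and Mitsunobu conditions and keeps O4 out of any later acyl shift.

Step 7
Reactants: 10 4α-triisopropylsilyl ether
Product: 11 5β,6β-diol of 10
Conditions: OsO4 (5 mol%), N-methylmorpholine N-oxide (NMO, 2 equiv), acetone/H2O (5:1), rt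
Reagents that add atoms: osmium tetroxide (catalytic oxygen carrier), O=[Os](=O)(=O)=O; N-methylmorpholine N-oxide, C[N+]1([O-])CCOCC1; water, O
Why: Catalytic OsO4/NMO syn-dihydroxylation: by the empirical anti rule for osmylation of allylic ethers the reagent should add to C5=C6 on the β face, opposite the pseudoaxial C1–O1 bond and the C4 silyloxy group, so both new hydroxyls are β.

Step 8
Reactants: 11 5β,6β-diol
Product: 14 2α,3β-diacetoxy-1α,5β,6β-triol 4α-TIPS ether (C7 benzoate), via hemiorthoester 12 (not isolated), via tertiary acetate 13 (not isolated)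
Conditions: O3, EtOAc, −78 °C; N2 purge; then Et3N (cat.), CH2Cl2, rt
Reagents that add atoms: ozone, [O-][O+]=O
Why: Ozone oxidation of an aldehyde-derived cyclic acetal to a hydroxy ester (insertion into the acetal C–H bond, loss of O2, collapse of the hemiorthoester) turns the acetaldehyde unit into the C2 acetyl group without acid; collapse is expected to leave the acetyl mainly on the axial tertiary O1, and triethylamine then relays it by cis-1,2 acyl shift to the secondary O2, the only reachable acceptor because O6 is trans-diaxial to O1 and O4 is silylated.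

Step 9
Reactants: 14 2α,3β-diacetoxy-1α,5β,6β-triol 4α-TIPS ether
Product: 15 4-O-TIPS ether of the target (1α,6α-epoxide, 5β-hydroxyl)
Conditions: PPh3, DIAD, THF, 0 °C → rt
Reagents that add atoms: none
Why: Mitsunobu cyclodehydration of a trans-diaxial 1,2-diol to an epoxide: the secondary 6β-hydroxyl is activated as an oxyphosphonium ion and displaced (3-exo-tet, inversion at C6) by the tertiary 1α-hydroxyl, which cannot be activated itself, while the 5β-hydroxyl has no anti-disposed internal nucleophile; the neutral medium avoids the acyl scrambling among O1, O2 and O7 that an alkoxide-mediated epoxide closure would invite.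

Step 10
Reactants: 15 4-O-TIPS ether of the target
Product: 16 CNP0171674.1 (1α,6α-epoxide; 2α,3β-diacetate; 4α,5β-diol; C7 benzoate)
Conditions: HF·pyridine, pyridine, THF, 0 °C → rt
Reagents that add atoms: none
Why: Fluoride-mediated desilylation under buffered, weakly acidic conditions should cleave only the Si–O bond, leaving the oxirane closed and the acetates and benzoate in place (no alkoxide, hence no acyl migration).

Compound list
1 | 4-hydroxybenzyl alcohol | OCc1ccc(O)cc1 | starting material
2 | benzoic acid | OC(=O)c1ccccc1 | starting material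
3 | 4-hydroxybenzyl benzoate | O=C(OCc1ccc(O)cc1)c1ccccc1 | intermediate
4 | 4-(benzoyloxymethyl)-4-hydroxycyclohexa-2,5-dien-1-one (achiral p-quinol) | O=C1C=CC(O)(COC(=O)c2ccccc2)C=C1 | intermediate
5 | acetaldehyde | CC=O | starting material
6 | hemiacetal of 4 at the tertiary oxygen, [1-(1-hydroxyethoxy)-4-oxocyclohexa-2,5-dien-1-yl]methyl benzoate (not isolated; hemiacetal epimers interconvert, the one leading to 7 is drawn) | C[C@@H](O)OC1(COC(=O)c2ccccc2)C=CC(=O)C=C1 | intermediate
7 | (2-methyl-5-oxo-3a,4,5,7a-tetrahydro-1,3-benzodioxol-7a-yl)methyl benzoate; cis-fused dioxolane enone with O1 and O2 α, C7 β, acetal methyl exo (cis to the hydrogen on C2) | C[C@H]1O[C@@H]2CC(=O)C=C[C@]2(COC(=O)c2ccccc2)O1 | intermediate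
8 | 3β-acetoxy derivative of 7 (acetate on C3, trans to O2) | C[C@H]1O[C@@H]2[C@@H](OC(C)=O)C(=O)C=C[C@]2(COC(=O)c2ccccc2)O1 | intermediate
9 | 3β-acetoxy-4α-hydroxy-5-ene, 1α,2α-O-ethylidene acetal, C7 benzoate | C[C@H]1O[C@@H]2[C@@H](OC(C)=O)[C@H](O)C=C[C@]2(COC(=O)c2ccccc2)O1 | intermediate
10 | 4α-triisopropylsilyl ether of 9 | C[C@H]1O[C@@H]2[C@@H](OC(C)=O)[C@H](O[Si](C(C)C)(C(C)C)C(C)C)C=C[C@]2(COC(=O)c2ccccc2)O1 | intermediate
11 | 5β,6β-diol of 10 | C[C@H]1O[C@@H]2[C@@H](OC(C)=O)[C@H](O[Si](C(C)C)(C(C)C)C(C)C)[C@@H](O)[C@@H](O)[C@]2(COC(=O)c2ccccc2)O1 | intermediate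
12 | hemiorthoester from 11 (2-hydroxy-2-methyl-1,3-dioxolane spanning O1 and O2; not isolated) | C[C@@]1(O)O[C@@H]2[C@@H](OC(C)=O)[C@H](O[Si](C(C)C)(C(C)C)C(C)C)[C@@H](O)[C@@H](O)[C@]2(COC(=O)c2ccccc2)O1 | intermediate
13 | tertiary acetate: 1α,3β-diacetoxy-2α,5β,6β-triol 4α-TIPS ether, C7 benzoate (not isolated) | CC(=O)O[C@]1(COC(=O)c2ccccc2)[C@H](O)[C@@H](OC(C)=O)[C@H](O[Si](C(C)C)(C(C)C)C(C)C)[C@@H](O)[C@H]1O | intermediate
14 | 2α,3β-diacetoxy-1α,5β,6β-trihydroxy-4α-(triisopropylsilyloxy)cyclohexane bearing 1β-CH2OBz | O[C@]1(COC(=O)c2ccccc2)[C@H](OC(C)=O)[C@@H](OC(C)=O)[C@H](O[Si](C(C)C)(C(C)C)C(C)C)[C@@H](O)[C@H]1O | intermediate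
15 | 4-O-triisopropylsilyl ether of the target (1α,6α-epoxide, 5β-hydroxyl, 2α,3β-diacetate, C7 benzoate) | CC(=O)O[C@H]1[C@H](O[Si](C(C)C)(C(C)C)C(C)C)[C@@H](O)[C@@H]2O[C@]2(COC(=O)c2ccccc2)[C@@H]1OC(C)=O | intermediate
16 | CNP0171674.1: 1α,6α-epoxide, 2α,3β-diacetate, 4α,5β-diol, C7 benzoate | CC(=O)O[C@H]1[C@H](O)[C@@H](O)[C@@H]2O[C@]2(COC(=O)c2ccccc2)[C@@H]1OC(C)=O | target

Total step count: 10. Longest linear sequence: 10 steps (1 → 16).

Steps most likely to fail

Step 3. The catalyst may discriminate poorly between the two enantiotopic enone arms, or the hemiacetal may revert and lose volatile acetaldehyde before ring closure. Fallback: the same C2–O bond is made by the known boronic acid-tethered oxa-Michael desymmetrisation. p-Quinol 4 and phenylboronic acid give the boronate hemiester F1. The quinine-derived bifunctional catalyst 1-[3,5-bis(trifluoromethyl)phenyl]-3-(9-deoxy-9-epi-quinin-9-yl)thiourea closes it to the cis-fused cyclic phenylboronate F2. H2O2 in pH 7 buffer releases the cis-diol F3. Acetalisation with 1,1-dimethoxyethane and pyridinium p-toluenesulfonate under thermodynamic control (methyl exo) returns to the route at 7.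

Step 8. Ozone may insert only slowly into the concave acetal C–H bond, carbinol C–H oxidation may compete, or the acetyl relay from O1 to O2 may stay incomplete. Fallback: the acetal is removed hydrolytically one stage earlier, while no vicinal diol is present. Silyl ether 10 is treated with aqueous CF3CO2H in CH2Cl2 to give the 1α,2α-diol F4; an acetyl shift between O3 and O2 at this stage would be harmless. Ac2O/pyridine acetylates the free secondary hydroxyl and leaves the tertiary one, giving the 2α,3β-diacetate F5. OsO4/NMO dihydroxylation of F5, again anti to the allylic oxygens, returns to the route at 14.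

Step 9. The cis-5,6-diol may hold the phosphorus as a dioxaphosphorane, or a hydride shift at the activated carbinol may give a ketone instead of displacement. Fallback: C6 is activated as a cyclic sulfate instead of an oxyphosphonium ion. Triol 14 with SOCl2/Et3N gives the 5,6-cyclic sulfite F6. RuCl3 (cat.)/NaIO4 oxidises it to the 5,6-cyclic sulfate F7. DBU in THF at low temperature lets the 1α-hydroxyl open the sulfate at C6 with inversion to the epoxy 5-hydrogen sulfate F8. Catalytic H2SO4 in moist THF hydrolyses the sulfate monoester and returns to the route at 15.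

Further compounds
F1 | step 3 | boronate hemiester of 4, [1-(hydroxy(phenyl)boranyloxy)-4-oxocyclohexa-2,5-dien-1-yl]methyl benzoate | OB(c1ccccc1)OC1(COC(=O)c2ccccc2)C=CC(=O)C=C1
F2 | step 3 | cis-fused cyclic phenylboronate enone (O1 and O2 α, C7 β) | c1ccccc1B1O[C@@H]2CC(=O)C=C[C@]2(COC(=O)c2ccccc2)O1
F3 | step 3 | 1α,2α-dihydroxy-4-oxocyclohex-5-ene bearing 1β-CH2OBz (cis-diol enone) | O[C@@H]1CC(=O)C=C[C@]1(COC(=O)c1ccccc1)O
F4 | step 8 | 3β-acetoxy-1α,2α-dihydroxy-4α-(triisopropylsilyloxy)cyclohex-5-ene bearing 1β-CH2OBz | O[C@]1(COC(=O)c2ccccc2)[C@H](O)[C@@H](OC(C)=O)[C@H](O[Si](C(C)C)(C(C)C)C(C)C)C=C1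
F5 | step 8 | 2α,3β-diacetoxy-1α-hydroxy-4α-(triisopropylsilyloxy)cyclohex-5-ene bearing 1β-CH2OBz | O[C@]1(COC(=O)c2ccccc2)[C@H](OC(C)=O)[C@@H](OC(C)=O)[C@H](O[Si](C(C)C)(C(C)C)C(C)C)C=C1
F6 | step 9 | 5β,6β-cyclic sulfite of 14 (either configuration at sulfur) | O[C@]1(COC(=O)c2ccccc2)[C@H](OC(C)=O)[C@@H](OC(C)=O)[C@H](O[Si](C(C)C)(C(C)C)C(C)C)[C@H]2OS(=O)O[C@@H]12
F7 | step 9 | 5β,6β-cyclic sulfate of 14 | O[C@]1(COC(=O)c2ccccc2)[C@H](OC(C)=O)[C@@H](OC(C)=O)[C@H](O[Si](C(C)C)(C(C)C)C(C)C)[C@H]2OS(=O)(=O)O[C@@H]12
F8 | step 9 | 5β-hydrogen sulfate of 15 (1α,6α-epoxide) | CC(=O)O[C@H]1[C@H](O[Si](C(C)C)(C(C)C)C(C)C)[C@@H](OS(=O)(=O)O)[C@@H]2O[C@]2(COC(=O)c2ccccc2)[C@@H]1OC(C)=O
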